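I carry one number, 0.187, or ten to the power −0.729: twice the dimerisation constant over the constant of Z + J, which I call w, the selectivity factor. J lost to J2 per Z consumed is w[J]/[Z].

| setting | red | green | blue | grey |
|---|---|---|---|---|
| Z | 0.050 M | 0.050 M | 0.050 M (fed, over 2.00 h) | 0.050 M |
| J | 1.10 equiv | 1.10 equiv | 1.10 equiv | 1.10 equiv (fed, over 2.00 h) |
| remark | one stirred flow tank at steady state, fed with the mixture as stated, mean residence time 4.0 h | a closed flask charged with all of it at once and left for 4.0 h | a stirred flask in which Z is dosed at a steady rate over 2.00 h without added volume, worked up at 4.0 h | all but J at the start; J goes in evenly over 2.00 h, the run ends at 4.0 h |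
| time |  | 4.0 h | 4.0 h | 4.0 h |

* the set-up with the highest amount of Z.J at the outlet or at the end, in percent of the Z put in ("none" if the first two lie within 2 percentage points) (red / green / blue / grey / none)
* amount of Z.J at the outlet or at the end, in percent of the Z put in, red
* amount of Z.J at the outlet or at the end, in percent of the Z put in, green
* amount of Z.J at the outlet or at the end, in percent of the Z put in, blue
* amount of Z.J at the outlet or at the end, in percent of the Z put in, grey

- two of one species on the left: rate k times its square, two consumed each time
- the stated concentrations are those of everything mixed, before any reaction; amounts are the same in each set-up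
- the feed brings no volume worth counting
- run time (green): 4.0 h

    2 J → J2 (k1 = 0.085 M⁻¹ min⁻¹)
    Z + J → Z.J (k2 = 0.91 M⁻¹ min⁻¹)
    Z.J ⇌ L (K3 = 4.1, k3 = 7.9 × 10⁻⁴ min⁻¹)

At the start of the feed [J]/[Z] is low in grey, where J is dosed into Z, and high in blue, where Z is dosed into J, against 1.10 as charged in green. So I put grey above green and blue below green. I bracket green. Dividing the two rates gives d[J]/d[Z] as one plus w[J]/[Z], which integrates in closed form. When J reaches zero, the decimal logarithm of the Z left, as a fraction of charge, is −1.20, so the residue is 6.29%. The J curve is convex and touches the line [Z] minus that residue at exhaustion, so J stays above this line. Integrating with the line caps the Z left at 11.9% at the end and 18.8% at mid-run.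

From below, I let the Z consumed drift forward to L for the whole run, which leaves 72.9% as Z.J in green. From above, neglecting the back step, I let what formed by mid-run drift for the second half and the rest not at all, which gives 86.4% as Z.J in green.

The forecast says 62% for red, 76% for green, 58% for blue and 79% for grey, and it names grey as best, on the ground of “keeping J scarce by dosing it into Z”. Its green value is more than my lower bound and less than my upper one.

The simulation gives 61.7% for red, 75.7% for green, 60.7% for blue and 79.1% for grey, so grey is best. With the conversion to L struck out, green gives 88.7%. Green's residue holds too: after 40.0 h its Z stands at 6.30% with J at 0%, matching the 6.29% from w.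

Take grey with 0.440 equiv of J, where J is the limiting reagent. Feed balancing consumption at the mean [Z] gives [J]/[Z] near 0.132, so w predicts 57.1% of Z left. The flask leaves 57.2% of Z, 0.88% of J and 38.1% of Z.J.

(The constants used here come from no measurement; the result is computed.)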